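Atom numbers follow the pyrido[1,2-a:3,4-b']diindole skeleton. The route rests on cutting the N12–C12a and C7a–C7b bonds of the NH-indole, whose C12a–C7a edge is shared with the central pyridine ring and whose C12a is bonded to C12b of the bromoindole. This reveals phenylhydrazine 7 and tricyclic ketone 6, whose carbonyl carbon becomes C12a and whose only α-methylene becomes C7a. Fischer indolisation of 6 thus builds the whole pyrrole ring of the second indole in one operation, giving pentacycle 9 at the 6,7-dihydro level. Ketone 6 comes from a bromoindole diester by Dieckmann closure; C13 formylation and C6–C7 dehydrogenation finish the achiral target.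

Key step: step 4

Assumption: the target has no stereocentre, axis or other stereogenic element, so it is one achiral compound and no enantiocontrol is needed; the only stereocentre on the way (C8 of 4 and 5, racemic) is removed in step 3.

Step 1
Reactants: 1 ethyl 6-bromo-1H-indole-2-carboxylate; 2 ethyl 4-bromobutanoate
Product: 3 ethyl 6-bromo-1-(4-ethoxy-4-oxobutyl)-1H-indole-2-carboxylate
Conditions: Cs2CO3, DMF, 60 °C
Reagents that add atoms: none
Why: SN2 N-alkylation, in which the indole N–H, acidified by the 2-ester, is deprotonated by carbonate and the indolide nitrogen displaces the primary bromide, C3 attack being disfavoured by the conjugated ester.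

Step 2
Reactants: 3 ethyl 6-bromo-1-(4-ethoxy-4-oxobutyl)-1H-indole-2-carboxylate
Product: 4 ethyl 3-bromo-9-oxo-6,7,8,9-tetrahydropyrido[1,2-a]indole-8-carboxylate (racemic at C8, in equilibrium with its enol)
Conditions: KOtBu, THF, 0 °C to rt; then 1 M HCl
Reagents that add atoms: none
Why: Dieckmann condensation, in which only the butanoate ester can enolise, so its enolate adds to the non-enolisable indole-2-ester carbonyl in a six-membered exo-trig closure and deprotonation of the β-keto ester drives the equilibrium; the new C8 centre is formed without control and is erased in step 3.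

Step 3
Reactants: 4 ethyl 3-bromo-9-oxo-6,7,8,9-tetrahydropyrido[1,2-a]indole-8-carboxylate
Product: 6 3-bromo-7,8-dihydropyrido[1,2-a]indol-9(6H)-one, via keto acid 5 (not isolated)
Conditions: 6 M HCl, AcOH, 100 °C
Reagents that add atoms: none
Why: Acid hydrolysis of the ester followed by β-keto acid decarboxylation through the cyclic six-membered transition state, with acid chosen over base to avoid retro-Claisen ring opening and with the aryl bromide inert.

Step 4
Reactants: 6 3-bromo-7,8-dihydropyrido[1,2-a]indol-9(6H)-one; 7 phenylhydrazine
Product: 9 3-bromo-6,7-dihydro-12H-pyrido[1,2-a:3,4-b']diindole, via phenylhydrazone 8 (not isolated)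
Conditions: PhNHNH2, AcOH, 80 °C; then conc. HCl, 100 °C
Reagents that add atoms: none
Why: Acid-catalysed condensation gives phenylhydrazone 8, which tautomerises to the ene-hydrazine across C9–C8 and, once N-protonated, undergoes the [3,3]-sigmatropic (diaza-Cope) shift that breaks N–N and joins C8 to an ortho carbon of the phenyl ring (the C7a–C7b bond of 9). After rearomatisation the aniline nitrogen adds to the C9 iminium carbon in a 5-exo-trig closure (the N12–C12a bond), and loss of ammonia from the aminal aromatises the new pyrrole ring. The closest known reaction type is the Fischer indole synthesis on cyclic aryl ketones such as 1-tetralone or 1-oxotetrahydrocarbazole, which give 2,3-ring-fused indoles. No stereocentre is formed. The step needs regioselective ene-hydrazine formation, which is secured because C9 has a single enolisable neighbour (C8H2, the other being the fully substituted aromatic C9a) and because the two ortho positions of phenylhydrazine are equivalent, so only one indole can result. The aryl bromide and the N-alkylindole should tolerate hot protic acid, and the slow stage is expected to be hydrazone formation at the weakly electrophilic 2-acylindole carbonyl.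

Step 5
Reactants: 9 3-bromo-6,7-dihydro-12H-pyrido[1,2-a:3,4-b']diindole
Product: 11 3-bromo-6,7-dihydro-12H-pyrido[1,2-a:3,4-b']diindole-13-carbaldehyde, via iminium chloride 10 (not isolated)
Conditions: POCl3, DMF, 0 °C to rt; then 2 M NaOH
Reagents that add atoms: N,N-dimethylformamide CN(C)C=O; water O
Why: Vilsmeier–Haack formylation, in which C13 is the only unsubstituted pyrrole-ring carbon (the 3-position of the N5 indole), so the chloroiminium ion attacks there and iminium salt 10 is hydrolysed to the aldehyde on basic work-up, which also cleaves any N12-formyl by-product.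

Step 6
Reactants: 11 3-bromo-6,7-dihydro-12H-pyrido[1,2-a:3,4-b']diindole-13-carbaldehyde
Product: 12 3-bromo-12H-pyrido[1,2-a:3,4-b']diindole-13-carbaldehyde
Conditions: DDQ, anhydrous 1,4-dioxane, rt to 80 °C
Reagents that add atoms: none
Why: DDQ dehydrogenation, in which hydride abstraction from C7 (the methylene on C7a, the 3-position of the NH-indole) gives an indole-stabilised cation that loses the C6 proton, driven by formation of the aromatic pyridine ring, while the 13-formyl group already in place lowers the electron density of the product and guards it against over-oxidation.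

Compound list
1 | ethyl 6-bromo-1H-indole-2-carboxylate | CCOC(=O)c1cc2ccc(Br)cc2[nH]1 | starting material
2 | ethyl 4-bromobutanoate | CCOC(=O)CCCBr | starting material
3 | ethyl 6-bromo-1-(4-ethoxy-4-oxobutyl)-1H-indole-2-carboxylate | CCOC(=O)CCCn1c(C(=O)OCC)cc2ccc(Br)cc21 | intermediate
4 | ethyl 3-bromo-9-oxo-6,7,8,9-tetrahydropyrido[1,2-a]indole-8-carboxylate (racemic) | CCOC(=O)C1CCn2c(C1=O)cc1ccc(Br)cc12 | intermediate
5 | 3-bromo-9-oxo-6,7,8,9-tetrahydropyrido[1,2-a]indole-8-carboxylic acid (racemic, not isolated) | OC(=O)C1CCn2c(C1=O)cc1ccc(Br)cc12 | intermediate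
6 | 3-bromo-7,8-dihydropyrido[1,2-a]indol-9(6H)-one | O=C1CCCn2c1cc1ccc(Br)cc12 | intermediate
7 | phenylhydrazine | NNc1ccccc1 | starting material
8 | 3-bromo-9-(2-phenylhydrazinylidene)-6,7,8,9-tetrahydropyrido[1,2-a]indole (C=N geometry immaterial, not isolated) | Brc1ccc2cc3C(=NNc4ccccc4)CCCn3c2c1 | intermediate
9 | 3-bromo-6,7-dihydro-12H-pyrido[1,2-a:3,4-b']diindole | Brc1ccc2cc3c4[nH]c5ccccc5c4CCn3c2c1 | intermediate
10 | N-[(3-bromo-6,7-dihydro-12H-pyrido[1,2-a:3,4-b']diindol-13-yl)methylidene]-N-methylmethanaminium chloride (not isolated) | C[N+](C)=Cc1c2ccc(Br)cc2n2CCc3c4ccccc4[nH]c3c12.[Cl-] | intermediate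
11 | 3-bromo-6,7-dihydro-12H-pyrido[1,2-a:3,4-b']diindole-13-carbaldehyde | O=Cc1c2ccc(Br)cc2n2CCc3c4ccccc4[nH]c3c12 | intermediate
12 | 3-bromo-12H-pyrido[1,2-a:3,4-b']diindole-13-carbaldehyde | O=Cc1c2ccc(Br)cc2n2ccc3c4ccccc4[nH]c3c12 | target

Total step count: 6. Longest linear sequence: 6 steps (1 to 12).

Steps most likely to fail

Step 4 (Fischer indolisation). Condensation may stall because the C9 carbonyl is a deactivated, vinylogous-amide-like 2-acylindole carbonyl, or the hydrazone may suffer N–N cleavage and tar formation in hot acid before the sigmatropic shift. The fallback sets out from 6 and comes back at 9, making the same two bonds in separate, non-sigmatropic events. The potassium enolate of 6 (KOtBu, 2.2 equiv, DMSO–THF, 0 °C to rt) should displace fluoride from 1-fluoro-2-nitrobenzene in an SNAr α-arylation, giving racemic 3-bromo-8-(2-nitrophenyl)-7,8-dihydropyrido[1,2-a]indol-9(6H)-one F1. Iron powder in AcOH at 80 °C should then reduce the nitro group to 8-(2-aminophenyl)-3-bromo-7,8-dihydropyrido[1,2-a]indol-9(6H)-one F2 (not isolated), whose aniline nitrogen condenses with the C9 carbonyl and tautomerises to 9. Iron is preferred to catalytic hydrogenation so that the aryl bromide is kept.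

Step 6 (DDQ dehydrogenation). Hydride abstraction from C7 may be sluggish on the formyl-bearing substrate, or the quinone may add to or over-oxidise the indole rings, and traces of water may intercept the C7 cation. The fallback sets out from 9 and comes back at 12 by inverting the order of the last two operations and avoiding the quinone. Activated MnO2 in refluxing toluene should aromatise the more electron-rich, formyl-free bridge to 3-bromo-12H-pyrido[1,2-a:3,4-b']diindole F3. Vilsmeier–Haack formylation (POCl3, DMF, then aqueous NaOH) at C13, the most nucleophilic position of this ring system, should then proceed through N-[(3-bromo-12H-pyrido[1,2-a:3,4-b']diindol-13-yl)methylidene]-N-methylmethanaminium chloride F4 (not isolated) to 12.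

Step 2 (Dieckmann condensation). Intermolecular Claisen condensation or ester cleavage by adventitious hydroxide may outrun ring closure, and the β-keto ester may reopen by retro-Claisen attack during work-up. The fallback sets out from 2 and comes back at 6, replacing enolate acylation by electrophilic acylation of the indole C2. Commercial 6-bromo-1H-indole F5 is N-alkylated with 2 (NaH, DMF, 0 °C to rt) to ethyl 4-(6-bromo-1H-indol-1-yl)butanoate F6. Saponification (LiOH, THF–water) gives 4-(6-bromo-1H-indol-1-yl)butanoic acid F7. Polyphosphoric acid at 90 °C should then close the six-membered ketone by intramolecular Friedel–Crafts acylation at C2, the only position that the tether can reach through a six-membered ring, to give 6.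

Further compounds
F1 | step 4 | 3-bromo-8-(2-nitrophenyl)-7,8-dihydropyrido[1,2-a]indol-9(6H)-one (racemic) | O=C1C(c2ccccc2[N+](=O)[O-])CCn2c1cc1ccc(Br)cc12
F2 | step 4 | 8-(2-aminophenyl)-3-bromo-7,8-dihydropyrido[1,2-a]indol-9(6H)-one (racemic, not isolated) | Nc1ccccc1C1CCn2c(C1=O)cc1ccc(Br)cc12
F3 | step 6 | 3-bromo-12H-pyrido[1,2-a:3,4-b']diindole | Brc1ccc2cc3c4[nH]c5ccccc5c4ccn3c2c1
F4 | step 6 | N-[(3-bromo-12H-pyrido[1,2-a:3,4-b']diindol-13-yl)methylidene]-N-methylmethanaminium chloride (not isolated) | C[N+](C)=Cc1c2ccc(Br)cc2n2ccc3c4ccccc4[nH]c3c12.[Cl-]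
F5 | step 2 | 6-bromo-1H-indole | Brc1ccc2cc[nH]c2c1
F6 | step 2 | ethyl 4-(6-bromo-1H-indol-1-yl)butanoate | CCOC(=O)CCCn1ccc2ccc(Br)cc21
F7 | step 2 | 4-(6-bromo-1H-indol-1-yl)butanoic acid | OC(=O)CCCn1ccc2ccc(Br)cc21
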